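Readings and results come from a simulation for substances that don't exist; scatter was added.

Which charge of reagent leaves most bis adduct after 25 h, and how much stands in the flask at the charge given?

| flask | substrate | reagent | remark | time |
|---|---|---|---|---|
| teal | 0.25 M | 0.38 M | run made earlier |  |
| ochre | 0.25 M | 1.5 M | run made earlier |  |
| flask | 0.25 M | 0.750 M |  | 25 h |

| run | time / h | bis adduct / % | single product / % |
|---|---|---|---|
| teal | 2.00 | 5.3 | 50.8 |
| teal | 4.00 | 9.5 | 41.8 |
| teal | 6.00 | 10.9 | 37.7 |
| teal | 8.00 | 14.0 | 35.4 |
| teal | 10.0 | 15.3 | 33.7 |
| teal | 12.0 | 16.8 | 34.4 |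
| teal | 15.0 | 18.6 | 32.2 |
| ochre | 2.00 | 33.6 | 30.8 |
| ochre | 4.00 | 40.2 | 16.4 |
| ochre | 6.00 | 40.6 | 12.0 |
| ochre | 8.00 | 39.0 | 9.5 |
| ochre | 10.0 | 38.1 | 8.0 |
| ochre | 12.0 | 34.8 | 6.9 |
| ochre | 15.0 | 31.1 | 3.9 |

(scatter of a reading: 0.5 percentage points)

* equivalents of reagent to substrate, everything else as given, that leave most bis adduct at 25 h
* the amount of bis adduct then, in percent of the substrate charged
* the amount of bis adduct with the amounts as given

- a species is counted by the substrate in it: one self-condensation product counts as two
- steps under discussion: substrate + reagent -> single product; reagent + single product -> bis adduct; reagent + bis adduct -> tris adduct; single product <-> isomer of the product; 2 substrate -> self-condensation product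

I divide the rate at which bis adduct forms by the rate at which it goes on to tris adduct. [reagent] and time cancel, and what stays is [single product]/[bis adduct] against one constant. The ochre readings top near 6.00 h, with 40.6 % bis adduct on 12.0 % single product, which gives 0.296: this is the turning ratio, a selectivity factor, the [single product]/[bis adduct] at which bis adduct stops rising.

With time gone, I expect a charge to move the date of the top more than its height. The date follows the dose, [reagent] × time, about 450 M·min at the ochre top. In the flask, about 0.500 M of reagent stands once each substrate has taken its first. Near the top each substrate carries about two, leaving 0.250 M, a mean of 0.375 M. So I date the flask's top at 20.0 h, and 25 h falls just beyond it, near the ochre reading of 39.0 %. A top dated exactly at 25 h needs 2.70 equivalents and holds about 40.6 %.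

The forecast is lower on all three: 2.4 equiv, 37 % and 34 %, saying that "over-reaction gives about 34%".

The simulation gives 40.5 % at the given charge, and 40.6 % at 2.86 equiv. At 25 h the flask makes bis adduct at 0.952 of the rate at which it uses it, and [single product]/[bis adduct] divided by the turning ratio is 1.03. The same flask read at 10 h gives 2.00, above one, so bis adduct should still be climbing there. Computed, it holds 35.3 %, less than at 25 h.

    substrate + reagent → single product (k = 0.00137 /M/s)
    reagent + single product → bis adduct (k = 8.55 × 10⁻⁵ /M/s)
    reagent + bis adduct → tris adduct (k = 2.74 × 10⁻⁵ /M/s)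
    single product ⇌ isomer of the product (K = 1.40, k = 1.18 × 10⁻⁴ /s)
    2 substrate → self-condensation product (k = 6.47 × 10⁻⁶ /M/s)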